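## Analysis of the target

Compound 9 is (2S)-5-hydroxy-6,7-dimethoxy-2-(3,4-dimethoxyphenyl)chroman-4-one, a flavanone. Ring A is a benzene ring carrying 5-OH, 6-OMe and 7-OMe with hydrogen at C8; it is fused to the dihydropyranone ring C (O1, C2, C3, C4=O), and ring B, a 3,4-dimethoxyphenyl group, sits on C2. C2 is the only stereocentre (S): it is benzylic, carries the ring oxygen O1 and lies β to the C4 ketone. This makes it labile, because base opens ring C by retro-oxa-Michael reaction to the achiral 2'-hydroxychalcone, and because the electron-rich ring B lets strong acid loosen the C2–O1 bond. The 5-hydroxyl is hydrogen-bonded to the C4 carbonyl and has to be told apart from two neighbouring methoxy groups on the same ring. The synthesis is hard for two reasons: one easily racemised stereocentre must be made late and under mild conditions, and exactly one of three contiguous ring A oxygens must be freed without a dealkylating reagent meeting that stereocentre. The strategy rests on the fact that C2 is the β-carbon of the enone in the corresponding chromone and is joined to ring B by the single C2–C1' bond. Rings A and C can therefore be built flat and achiral, ring B can arrive as an aryl nucleophile in the step that makes C2 stereogenic, and the peri relation of the C5 oxygen to the C4 carbonyl allows selective ether cleavage at the chromone stage.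

## Retrosynthetic reasoning

**9 ⇒ 8.** The last operation touches no skeletal bond. The O–H of the C5 phenol of 9 is traced back to the O–CH2Ph bond of benzyl ether 8. A free, chelated 5-hydroxyl in the acceptor would lower the electrophilicity of the enone and could bind the metal, so the oxygen is masked during the C–C bond formation. Benzyl is chosen because it leaves by hydrogenolysis in a neutral medium, which should not epimerise C2.

**8 ⇒ 6 + 7.** The C2–C1' bond is cut. This is the only bond whose formation creates the stereocentre, and everything on either side of it is flat: chromone 6 and boronic acid 7. Cutting here makes the route convergent and defers all stereochemistry to one catalytic event. The forward reaction must deliver the aryl group to C2 (not C3) of 6 through one enantioface and stop at the 1,4-adduct without dehydrogenation to the flavone.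

**6 ⇒ 5 ⇒ 4.** The C5 ether is exchanged: the benzyl ether 6 comes from phenol 5, and 5 from the trimethyl ether 4 by removal of one methyl group. The three methoxy groups of 4 differ only in their relation to the C4 carbonyl, and the peri one can be singled out by chelation to a boron Lewis acid. Doing this on the achiral chromone means the Lewis acid never sees C2 as a stereocentre.

**4 ⇒ 2 (through 3).** Ring C is opened at O1–C2 and C2–C3. C2 is a single carbon at the formyl oxidation level, so it can come from a formamide acetal that condenses with the methyl ketone of 2 to enaminone 3. The ortho-hydroxyl of 3 then displaces the amine to close the pyranone. This builds ring C with no substituent at C2, as the key step requires.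

**2 ⇒ 1.** The C4–C4a bond (aryl–acyl) is cut, leading to phenol 1. Because 1 is symmetric, its two free ring positions are equivalent and both lie ortho to the hydroxyl, so acylation can give only one regioisomer. All ring A oxygens come from a single commercial compound.

## Alternatives that were turned down

**Alternative 1: oxa-Povarov-type annulation with a ketene acetal.**
- Disconnection: C2–C3 and C4–C4a of ring C, a formal [4+2] between an O-aryl oxocarbenium ion and a two-carbon ketene acetal.
- Forward key step: racemic (3,4-dimethoxyphenyl)(3,4,5-trimethoxyphenoxy)methyl acetate A1 would be ionised by a confined chiral imidodiphosphorimidate acid. 1,1-Dimethoxyethene A2 would add to C2 inside the chiral ion pair, and the resulting dimethoxycarbenium ion would alkylate the ortho position of the phenoxy ring. The product would be (2S)-4,4,5,6,7-pentamethoxy-2-(3,4-dimethoxyphenyl)chromane A3, the C4 dimethyl ketal.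
- For it: one step forms two C–C bonds, ring C and the stereocentre, and does so enantioconvergently from a racemate. The symmetry of the phenoxy ring removes any regiochemical question. The ketal blocks retro-oxa-Michael opening.
- Against it: the cation next to the 3,4-dimethoxyphenyl group is strongly stabilised and long-lived, which weakens ion pairing. A2 oligomerises and hydrolyses readily under acid. The mixed acetal A1 is fragile. This pairing of an aryloxy oxocarbenium ion with a ketene acetal has no precedent on this substrate class. The product still carries a 5-methyl ether, so after ketal hydrolysis a Lewis acid would have to cleave it on the finished flavanone, where ring B makes C2–O1 ionisable.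
- Comparison: it is stronger in bonds formed per step and about equal in length (roughly five steps). The chosen route offers a key step of a known reaction class on chromones and places the dealkylation before C2 exists.

**Alternative 2: aryl ether coupling of a 1,3-diol.**
- Disconnection: O1–C8a.
- Forward key step: in (1R,3S)-1-(2-bromo-4,5,6-trimethoxyphenyl)-3-(3,4-dimethoxyphenyl)propane-1,3-diol A4, the hydroxyl on the ring B carbon would couple with the aryl bromide under Pd(OAc)2, a bulky di-tert-butyl biarylphosphine and Cs2CO3. This would give (2S,4R)-5,6,7-trimethoxy-2-(3,4-dimethoxyphenyl)chroman-4-ol A5. Oxidation at C4 and 5-O-demethylation would follow.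
- For it: C2 is set as a carbinol carbon by well-understood carbonyl chemistry, independent of the acceptor ability of an electron-rich chromone. It cannot racemise by ring opening until the ketone appears at the very end. On predictability of stereocontrol this alternative is the stronger one.
- Against it: two stereocentres are built and one is then destroyed. The aryl bromide bears three methoxy groups and should add slowly to zerovalent palladium. Both hydroxyls are secondary and benzylic and can undergo β-hydride elimination from the palladium alkoxide instead of C–O reductive elimination. Hot Cs2CO3 is a harsh medium. The late demethylation problem of Alternative 1 returns.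
- Comparison: with the preparation of A4 the sequence is about ten steps and linear. The chosen route needs about half that and is convergent.

**Alternative 3: Friedel–Crafts closure of ring C on the symmetric aryl ether.**
- Disconnection: C4–C4a.
- Forward key step: (3S)-3-(3,4-dimethoxyphenyl)-3-(3,4,5-trimethoxyphenoxy)propanoic acid A6, as its mixed trifluoroacetic anhydride, would acylate the ring A carbon ortho to the ether oxygen. This would give (2S)-5,6,7-trimethoxy-2-(3,4-dimethoxyphenyl)chroman-4-one A7.
- For it: both ortho positions are equivalent and strongly activated, so the ring closure is regiochemically certain. No metal catalysis is needed. Phenol 1 is used directly without a protecting-group exchange. On these points it is as strong as or stronger than the chosen route, and the length is similar.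
- Against it: the stereocentre of A6 is a benzylic aryl ether carbon next to a strongly donating ring and β to the activated carboxyl. Installing it by Mitsunobu etherification of an electron-rich benzylic alcohol with 1 risks partial ionisation and elimination. The acidic acylation medium can then ionise C–O or expel the phenol by β-elimination. A7 also has to be demethylated at C5 with a Lewis acid afterwards.
- Comparison: the stereocentre would pass through three ionisation-prone operations after it is made. In the chosen route C2 is created in the penultimate step and afterwards meets only neutral hydrogenolysis.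

Key step: step 5

Assumption: with this catalyst type the (S)-ligand is known to deliver the aryl group to the face of cyclic enones that corresponds to 2R in a chromone, so the (R)-ligand is taken as the one that gives 2S. If the sense is opposite on this substrate, the (S)-ligand is used and nothing else changes.

## Route

Step 1
Reactants: 1 3,4,5-trimethoxyphenol
Product: 2 1-(6-hydroxy-2,3,4-trimethoxyphenyl)ethan-1-one
Conditions: AcOH, BF3·OEt2, 90 °C; aq. NaOAc work-up
Reagents that add atoms: acetic acid, CC(=O)O
Why: Friedel–Crafts (Fries-type) ortho-acylation of a highly activated phenol; the two free ring positions of symmetric 1 are equivalent, so only one ketone can form, and its boron chelate is deactivated towards a second acylation.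

Step 2
Reactants: 2 1-(6-hydroxy-2,3,4-trimethoxyphenyl)ethan-1-one
Product: 4 5,6,7-trimethoxy-4H-chromen-4-one, via enaminone 3 (not isolated)
Conditions: Me2NCH(OMe)2, toluene, 110 °C; concentrate; conc. HCl, CH2Cl2, 40 °C
Reagents that add atoms: N,N-dimethylformamide dimethyl acetal, COC(OC)N(C)C
Why: Condensation of the methyl ketone with the amide acetal gives the β-enaminone, and acid then promotes intramolecular oxa-Michael addition of the ortho-hydroxyl followed by loss of dimethylamine (enaminone chromone synthesis); the only hydroxyl present fixes the ring A pattern as 5,6,7.

Step 3
Reactants: 4 5,6,7-trimethoxy-4H-chromen-4-one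
Product: 5 5-hydroxy-6,7-dimethoxy-4H-chromen-4-one
Conditions: BCl3 (1.2 equiv), CH2Cl2, −78 to 0 °C; aq. NaHCO3
Reagents that add atoms: none
Why: Chelation-controlled ether cleavage: boron bound to the C4 carbonyl reaches only the peri 5-methoxy oxygen, and chloride removes that methyl group through a six-membered chelate. Limited reagent and low temperature should leave the 6- and 7-ethers alone, and no stereocentre exists yet.

Step 4
Reactants: 5 5-hydroxy-6,7-dimethoxy-4H-chromen-4-one
Product: 6 5-(benzyloxy)-6,7-dimethoxy-4H-chromen-4-one
Conditions: BnBr, K2CO3, Bu4NI (cat.), DMF, 70 °C
Reagents that add atoms: benzyl bromide, BrCc1ccccc1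
Why: Williamson etherification of the chelated phenol, helped by a polar aprotic solvent, warmth and in situ benzyl iodide; the benzyl ether breaks the hydrogen bond to C4=O and can later be removed without acid or base.

Step 5
Reactants: 6 5-(benzyloxy)-6,7-dimethoxy-4H-chromen-4-one; 7 3,4-dimethoxyphenylboronic acid
Product: 8 (2S)-5-(benzyloxy)-6,7-dimethoxy-2-(3,4-dimethoxyphenyl)chroman-4-one
Conditions: 7 (2.5 equiv), Pd(OCOCF3)2 (10 mol %), (R)-4-tert-butyl-2-(pyridin-2-yl)-4,5-dihydrooxazole (12 mol %), NH4PF6 (30 mol %), H2O (5 equiv), ClCH2CH2Cl, 60 °C
Reagents that add atoms: none
Why: Cationic divalent palladium carrying the pyridine-oxazoline ligand transmetalates with 7 to an arylpalladium species, the C2=C3 bond of 6 coordinates, and migratory insertion puts the 3,4-dimethoxyphenyl group on C2 and palladium on C3; the palladium enolate is protonated by water, which releases 8 and returns the catalyst with no change of oxidation state. The closest known reaction type is the asymmetric conjugate addition of arylboronic acids to cyclic enones and chromones under divalent palladium and pyridine-oxazoline ligands. No ring is closed: rings A and C are already present in 6 and only the trigonal C2 becomes tetrahedral. The new stereocentre C2 is controlled by the catalyst alone, the tert-butyl group on the oxazoline blocking one quadrant beside the aryl–palladium bond so that the flat chromone inserts through one enantioface; the (R)-ligand is chosen to give 2S. Regioselectivity for C2 over C3 follows from the polarisation of the vinylogous ester, C2 being the β-carbon bound to O1. Selectivity for 1,4-addition over Heck-type β-hydride elimination to the flavone rests on fast protonolysis of the enolate by the added water while the PF6 counterion keeps the metal cationic. The 5-benzyl ether removes the chelated phenol that would deactivate the carbonyl and bind the metal, and the near-neutral medium avoids retro-oxa-Michael opening of 8, which would racemise C2. The excess of 7 compensates for protodeboronation of the electron-rich boronic acid.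

Step 6
Reactants: 8 (2S)-5-(benzyloxy)-6,7-dimethoxy-2-(3,4-dimethoxyphenyl)chroman-4-one
Product: 9 (2S)-5-hydroxy-6,7-dimethoxy-2-(3,4-dimethoxyphenyl)chroman-4-one
Conditions: H2 (1 atm), 10% Pd/C, EtOAc, rt
Reagents that add atoms: none
Why: Catalytic hydrogenolysis of the aryl benzyl ether should be much faster than cleavage of the cyclic C2–O1 benzylic ether or reduction of the aryl ketone; the medium is neutral, so C2 should keep its configuration.

## Compound list

1 | 3,4,5-trimethoxyphenol | COc1cc(O)cc(OC)c1OC | starting material
2 | 1-(6-hydroxy-2,3,4-trimethoxyphenyl)ethan-1-one | CC(=O)c1c(O)cc(OC)c(OC)c1OC | intermediate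
3 | (E)-3-(dimethylamino)-1-(6-hydroxy-2,3,4-trimethoxyphenyl)prop-2-en-1-one | CN(C)/C=C/C(=O)c1c(O)cc(OC)c(OC)c1OC | intermediate (not isolated)
4 | 5,6,7-trimethoxy-4H-chromen-4-one | COc1cc2occc(=O)c2c(OC)c1OC | intermediate
5 | 5-hydroxy-6,7-dimethoxy-4H-chromen-4-one | COc1cc2occc(=O)c2c(O)c1OC | intermediate
6 | 5-(benzyloxy)-6,7-dimethoxy-4H-chromen-4-one | O=c1ccoc2cc(OC)c(OC)c(OCc3ccccc3)c12 | intermediate
7 | 3,4-dimethoxyphenylboronic acid | COc1ccc(B(O)O)cc1OC | starting material
8 | (2S)-5-(benzyloxy)-6,7-dimethoxy-2-(3,4-dimethoxyphenyl)chroman-4-one | COc1ccc([C@@H]2CC(=O)c3c(cc(OC)c(OC)c3OCc4ccccc4)O2)cc1OC | intermediate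
9 | (2S)-5-hydroxy-6,7-dimethoxy-2-(3,4-dimethoxyphenyl)chroman-4-one | COc1ccc([C@@H]2CC(=O)c3c(cc(OC)c(OC)c3O)O2)cc1OC | target

## Step count and risks

Total step count: 6. Longest linear sequence: 6 steps, from 1 to 9; 7 is bought and enters in step 5.

**Step 5, the key step.** The most likely failure is slow insertion into this electron-rich, peri-substituted chromone, so that protodeboronation and homocoupling of 7 use up the nucleophile. The second is incomplete enantioface discrimination, because the benzyloxy group changes the shape of the acceptor near the carbonyl. The fallback separates bond formation from stereocontrol; it sets out from 6 and returns at 8.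
- Copper-catalysed 1,4-addition of commercial 3,4-dimethoxyphenylmagnesium bromide to 6 (CuBr·SMe2, Me3SiCl, THF, −78 °C) would give the racemic silyl enol ether {[5-(benzyloxy)-2-(3,4-dimethoxyphenyl)-6,7-dimethoxy-2H-chromen-4-yl]oxy}trimethylsilane F1.
- Mild acidic work-up would hydrolyse F1 to racemic 5-(benzyloxy)-6,7-dimethoxy-2-(3,4-dimethoxyphenyl)chroman-4-one F2.
- Kinetic resolution by asymmetric transfer hydrogenation (RuCl(p-cymene)[(R,R)-TsDPEN], HCO2H/NEt3, EtOAc) is expected to reduce the (2R)-enantiomer to (2R,4R)-5-(benzyloxy)-6,7-dimethoxy-2-(3,4-dimethoxyphenyl)chroman-4-ol F3. The unreacted (2S)-ketone, which is 8, would be separated by chromatography.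
- The price is that at most half of the material is kept.

**Step 6.** The most likely failure is over-reduction: hydrogenolysis of the benzylic C2–O1 bond, made easier by the electron-rich ring B, which opens ring C and destroys the stereocentre, or reduction of the C4 ketone. The fallback is non-reductive; it sets out from 8 and returns at 9 with no new compound. BCl3 with pentamethylbenzene as cation scavenger in CH2Cl2 at −78 °C cleaves the chelation-activated benzyl ether much faster than the methyl ethers. It would be quenched cold to keep the exposure of C2–O1 to the Lewis acid short.

**Step 4.** The most likely failure is incomplete alkylation of the hydrogen-bonded, doubly flanked phenol, or opening of the pyranone by base at the temperature needed. The fallback changes the protecting group; it sets out from 5 and returns at 9, bypassing 6 and 8.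
- Acetylation (Ac2O, pyridine, DMAP) should give 6,7-dimethoxy-4-oxo-4H-chromen-5-yl acetate F4. The acetate also lowers the electron density of the acceptor.
- The conditions of step 5 applied to F4 and 7 should give (2S)-2-(3,4-dimethoxyphenyl)-6,7-dimethoxy-4-oxochroman-5-yl acetate F5.
- Acid-catalysed methanolysis (catalytic HCl in MeOH, rt) would release 9 without hydrogen or base.

## Further compounds

F1 | step 5 | {[5-(benzyloxy)-2-(3,4-dimethoxyphenyl)-6,7-dimethoxy-2H-chromen-4-yl]oxy}trimethylsilane (racemic) | COc1ccc(C2C=C(O[Si](C)(C)C)c3c(cc(OC)c(OC)c3OCc4ccccc4)O2)cc1OC
F2 | step 5 | racemic 5-(benzyloxy)-6,7-dimethoxy-2-(3,4-dimethoxyphenyl)chroman-4-one | COc1ccc(C2CC(=O)c3c(cc(OC)c(OC)c3OCc4ccccc4)O2)cc1OC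
F3 | step 5 | (2R,4R)-5-(benzyloxy)-6,7-dimethoxy-2-(3,4-dimethoxyphenyl)chroman-4-ol | COc1ccc([C@H]2C[C@@H](O)c3c(cc(OC)c(OC)c3OCc4ccccc4)O2)cc1OC
F0 | step 6 | none | none
F4 | step 4 | 6,7-dimethoxy-4-oxo-4H-chromen-5-yl acetate | CC(=O)Oc1c(OC)c(OC)cc2occc(=O)c12
F5 | step 4 | (2S)-2-(3,4-dimethoxyphenyl)-6,7-dimethoxy-4-oxochroman-5-yl acetate | COc1ccc([C@@H]2CC(=O)c3c(cc(OC)c(OC)c3OC(C)=O)O2)cc1OC
A1 | alternative 1 | (3,4-dimethoxyphenyl)(3,4,5-trimethoxyphenoxy)methyl acetate (racemic) | COc1ccc(C(OC(C)=O)Oc2cc(OC)c(OC)c(OC)c2)cc1OC
A2 | alternative 1 | 1,1-dimethoxyethene | C=C(OC)OC
A3 | alternative 1 | (2S)-4,4,5,6,7-pentamethoxy-2-(3,4-dimethoxyphenyl)chromane | COc1ccc([C@@H]2CC(OC)(OC)c3c(cc(OC)c(OC)c3OC)O2)cc1OC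
A4 | alternative 2 | (1R,3S)-1-(2-bromo-4,5,6-trimethoxyphenyl)-3-(3,4-dimethoxyphenyl)propane-1,3-diol | COc1ccc([C@@H](O)C[C@@H](O)c2c(Br)cc(OC)c(OC)c2OC)cc1OC
A5 | alternative 2 | (2S,4R)-5,6,7-trimethoxy-2-(3,4-dimethoxyphenyl)chroman-4-ol | COc1ccc([C@@H]2C[C@@H](O)c3c(cc(OC)c(OC)c3OC)O2)cc1OC
A6 | alternative 3 | (3S)-3-(3,4-dimethoxyphenyl)-3-(3,4,5-trimethoxyphenoxy)propanoic acid | COc1ccc([C@H](CC(=O)O)Oc2cc(OC)c(OC)c(OC)c2)cc1OC
A7 | alternative 3 | (2S)-5,6,7-trimethoxy-2-(3,4-dimethoxyphenyl)chroman-4-one | COc1ccc([C@@H]2CC(=O)c3c(cc(OC)c(OC)c3OC)O2)cc1OC
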